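The runs were computed with constants of no real substance; scatter was added.

I start from the ends of the runs.

the same everywhere: E 0.050 M

| run | G | remark | time |
|---|---|---|---|
| green | 0.067 M | run made earlier |  |
| grey | 0.23 M | run made earlier |  |
| delta | 0.0500 M |  | 8.0 h |
| epsilon | 0.150 M |  | 8.0 h |

| run | time / h | Q / % | Z / % | X / % | J / % | E / % |
|---|---|---|---|---|---|---|
| green | 0.667 | 0 | 19.2 | 5.3 | 1.0 | 41.7 |
| green | 1.00 | 0.4 | 27.4 | 10.5 | 1.9 | 30.3 |
| green | 1.33 | 0.8 | 36.4 | 17.5 | 2.3 | 21.5 |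
| green | 2.50 | 3.5 | 45.2 | 35.5 | 4.1 | 5.4 |
| green | 3.00 | 0 | 44.3 | 39.9 | 6.4 | 3.4 |
| green | 5.00 | 2.6 | 41.2 | 48.6 | 5.5 | 0 |
| green | 8.00 | 0 | 40.8 | 53.7 | 4.9 | 0.6 |
| grey | 0.417 | 0.1 | 24.5 | 2.3 | 3.8 | 18.0 |
| grey | 1.33 | 2.9 | 62.4 | 12.3 | 7.5 | 0.6 |
| grey | 2.50 | 2.3 | 68.9 | 20.3 | 9.0 | 0.5 |
| grey | 3.00 | 2.9 | 67.0 | 20.2 | 8.6 | 0.1 |
| grey | 5.00 | 3.9 | 67.9 | 20.3 | 11.3 | 1.2 |
| grey | 6.00 | 4.6 | 69.1 | 20.4 | 8.9 | 0 |
| grey | 8.00 | 2.4 | 68.0 | 19.5 | 10.5 | 0.4 |

(readings scatter by 1 percentage point)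

- which of these there is most of at the end, counted by the E in it, delta (Z / Q / X / J)
- which of these there is most of at the end, counted by the E in it, epsilon (Z / Q / X / J)
- amount of the one of these that there is most of at the end, in percent of the E charged, delta
- amount of the one of these that there is most of at the end, in percent of the E charged, epsilon

- steps under discussion: E + G <-> L; D -> X; G + X <-> J; L -> Z; J <-> Q; Z <-> J; E -> D

By the steps under discussion, Z, J and Q each hold one E and one G, while X holds E but no G. E reads 0.6% at the end of green and 0.4% at the end of grey, so I count the E as either X or the pool of Z, J and Q. Green ends with a pool of 45.7% against X at 53.7%, which reads 19.3 M⁻¹ for pool over X per free cG. Grey, with a pool of 80.9%, reads 21.9 M⁻¹. I carry the mean, 20.6 M⁻¹, as the share constant K: pool over X, divided by free cG, an apparent equilibrium constant. Z reads 85.9% of the two pools together.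

Now the settings, by hand. By K, with E held, raising G raises the pool. At 0.150 M in epsilon, K with the charged G gives a pool of 75.5%. Putting the G this takes back in gives 69.8%, and once more 70.3%, so I expect Z at 60.4%.

E enters through that subtraction, and in delta its charge equals that of G. The rounds there go from 50.7% to 33.7%, a wider swing than in epsilon. So I restart from their middle, get 37.3%, and settle between this figure and that middle, which leaves X at 60.3%.

Time I read from the runs. Grey's X reads 20.3% at 2.50 h and 19.5% at 8.00 h, but green's reads 48.6% at 5.00 h and 53.7% at 8.00 h, so in delta, with less G than green, I allow that X may still be climbing at 8.0 h.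

The forecast names X at 59% (55% to 63%) for delta and Z at 60% (56% to 64%) for epsilon, saying: "The rest is a split between X and the Z/J/Q pool." My X in delta stands above its figure.

The flask gives X at 61.1% in delta and Z at 59.4% in epsilon.

    E + G ⇌ L (K = 321 M⁻¹, k = 0.00493 M⁻¹ s⁻¹)
    D → X (k = 4.17 × 10⁻⁴ s⁻¹)
    G + X ⇌ J (K = 2.20 M⁻¹, k = 0.00318 M⁻¹ s⁻¹)
    L → Z (k = 5.09 × 10⁻⁴ s⁻¹)
    J ⇌ Q (K = 0.325, k = 2.45 × 10⁻⁴ s⁻¹)
    Z ⇌ J (K = 0.130, k = 1.97 × 10⁻⁴ s⁻¹)
    E → D (k = 8.58 × 10⁻⁵ s⁻¹)

Epsilon with 0.60 M of G has 12.0 equiv of G to E. K with the charged G gives a pool of 92.5%. Putting the G it takes back in leaves free cG at 0.554 M and the pool at 91.9%, so X comes to 8.10% and Z to 78.9%. That flask holds X at 8.34% and Z at 78.2% at 8.00 h.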